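(The numbers in the tables come from a simulation on assumed constants.)

Amounts first: in the flask 0.180 M of solid reagent stands against 0.30 M of starting material, so there is less solid than starting material.

| flask | starting material | solid reagent | remark | time |
|---|---|---|---|---|
| elm | 0.20 M (in portions, 2) | 0.18 M | run made earlier; portions every 15 s |  |
| birch | 0.45 M (in portions, 2) | 0.18 M | run made earlier; portions every 15 s |  |
| ash | 0.30 M (in portions, 2) | 0.27 M | run made earlier; portions every 15 s |  |
| flask | 0.30 M (in portions, 2) | 0.180 M | the portions of starting material follow each other after 15 s, the first at the start | 5.0 min |

- elm (time / min: starting material / %, target / %, intermediate / %): 0.417: 78, 2, 24; 0.833: 49, 5, 49; 1.33: 37, 12, 51; 2.50: 31, 22, 41; 5.00: 28, 44, 27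
- birch (time / min: starting material / %, target / %, intermediate / %): 0.417: 83, 0, 19; 1.33: 65, 7, 30; 2.50: 63, 15, 22; 4.00: 60, 20, 17; 5.00: 62, 24, 15
- ash (time / min: starting material / %, target / %, intermediate / %): 0.417: 79, 0, 22; 1.33: 34, 9, 57; 2.50: 28, 24, 45; 4.00: 28, 39, 35; 5.00: 25, 47, 31

(readings scatter by 1.5 percentage points)

- given per volume of solution although it is solid: solid reagent
- at the start none of the solid reagent is in solution
- the reaction counts as stopped when no species that holds the starting material changes by six tenths of a point or more over the second half of the time

- which holds at 5.0 min: what has brought the reaction to rest, or that it has not come to rest (for what has run out or reacted, a solid counts together with what of it has only dissolved) (forward and back rates have come level / it is still moving / all of the starting material has reacted / the partner has run out first)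
- share of the starting material used up at 5.0 min
- target at 5.0 min, in percent of the starting material charged
- intermediate at 5.0 min, in percent of the starting material charged

- Birch has used 0.171 M of starting material by 5.00 min, close to its 0.18 M of solid reagent, so read the use as one for one.
- Carry 60.0% for the flask: this is the solid ceiling, c(solid reagent)/c(starting material), the conversion the charged solid can pay for. Solid reagent is the limiting reagent here.
- For the start of the curve, take ash, which has the flask's c(starting material) but more solid reagent: by the reading it has used 21.0% by 0.417 min.
- For the knee, take birch: by 1.33 min it has used 87.5% of its solid, and its curve then flattens.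
- For the level, compare the solid used by 5.00 min: 95.0% in birch and 80.0% in elm. The flask's ratio of starting material to solid lies between theirs, so expect a conversion between 48.0% and 57.0%.
- Elm and birch have the flask's c(solid reagent), and over the second half target still climbs in elm from 22% to 44% and in birch from 15% to 24%, so expect the flask to be still moving.
- The forecast says it is still moving, with conversion 55.5%, target 34% and intermediate 21.5%, on the ground “so the solid caps conversion”.
- The flask's outcome is: it is still moving; its conversion is 54.9%, its target 34.5% and its intermediate 20.5%.

    starting material + partner ⇌ intermediate (K = 32.0 /M, k = 0.311 /M/s)
    solid reagent ⇌ partner, rate k2*(cs2 - [partner]) while solid is left; crystals form when [partner] > cs2 (solubility = 0.140 M, k = 0.0539 /s)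
    intermediate ⇌ target (K = 20.0, k = 0.00406 /s)

- The flask's conversion stands 5.1 percentage points under the ceiling at 5.00 min, with undissolved solid reagent at 0% of its charge and partner at 0.0152 M. At 0.276 min in the flask, starting material has a half-life of 0.62 min by the forward rate of its step with partner alone, shorter than the 2.8 min of intermediate by the forward rate into target alone.
- On the neighbour with 0.51 M of starting material, the ceiling is 35.3%. That flask gives conversion 34.1%, with target 22.1% and intermediate 12.1%.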